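The easy error in these flasks is to time the second exchange against the incoming ligand as charged, when part of that ligand sits in another form. The flasks share one charge and differ in how the starting complex goes in and how warm they are kept.

common to all: incoming ligand 4.00 mM; leaving ligand 2.50 mM; time 1.0 min
- green: starting complex 5.0 mM (fed, over 50 s); the addition at 60 °C, then warmed to 80 °C; the feed brings no volume worth counting
- blue: starting complex 5.0 mM; everything together at the start at 60 °C, warmed to 80 °C at 50 s
- red: starting complex 5.0 mM; everything together at the start; temperature 80 °C
- amber: starting complex 5.0 mM (fed, over 50 s); all else is in the flask from the start; the feed brings no volume worth counting; temperature 80 °C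

- the flask with the highest share of complex with one exchanged in complex with one exchanged plus complex with two exchanged ("all alike" if they lie within 1.5 percentage points) (green / blue / red / amber / all alike)
- share of complex with one exchanged in complex with one exchanged plus complex with two exchanged at the end, green
- share of complex with one exchanged in complex with one exchanged plus complex with two exchanged at the end, blue
- share of complex with one exchanged in complex with one exchanged plus complex with two exchanged at the end, red
- share of complex with one exchanged in complex with one exchanged plus complex with two exchanged at the end, amber

- percent here means starting complex units held: one side product counts as two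
- at 80 °C the constants are as listed, elsewhere as the activation energies and enthalpies make them

Two people argue at the board over this scheme:

    incoming ligand ⇌ dormant form (K1 = 3.8, k1 = 2.99 /s, Ea1 = 80.0 kJ/mol, ΔH1 = −26.0 kJ/mol)
    starting complex + incoming ligand ⇌ leaving ligand + complex with one exchanged (K2 = 0.72, k2 = 55.8 /M/s, Ea2 = 54.0 kJ/mol, ΔH2 = −28.0 kJ/mol)
    complex with three exchanged + incoming ligand ⇌ leaving ligand + complex with four exchanged (K3 = 0.395, k3 = 176 /M/s, Ea3 = 39.0 kJ/mol, ΔH3 = −9.00 kJ/mol)
    complex with one exchanged + incoming ligand ⇌ leaving ligand + complex with two exchanged (K4 = 4.8, k4 = 18.3 /M/s, Ea4 = 38.0 kJ/mol, ΔH4 = −10.0 kJ/mol)
    complex with two exchanged + incoming ligand ⇌ leaving ligand + complex with three exchanged (K5 = 21.8, k5 = 33.0 /M/s, Ea5 = 53.0 kJ/mol, ΔH5 = −1.00 kJ/mol)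
    starting complex + complex with one exchanged → side product (k6 = 33.7 /M/s, Ea6 = 39.0 kJ/mol)
    starting complex → decomposition product (k7 = 9.56 × 10⁻⁵ /s, Ea7 = 100 kJ/mol)
    (constants at 80 °C)

The first speaker argues for thermodynamic control. In red, complex with one exchanged has a half-life of 0.16 min by the forward step with the ligand as charged, short against the time of 1.0 min. She therefore takes the exchange to be at equilibrium. The flasks have one charge and end at 80 °C, so she says "all alike", with a share of 11.5% from K4 and the charged c(incoming ligand) and c(leaving ligand).

The second speaker argues for kinetic control, and this reckoning is my own. In red, the incoming ligand has a forward half-life of 0.23 s towards dormant form, far below the time. So at the start it splits at once, and I take c(incoming ligand) free as 0.833 mM. Define the free-ligand clock as the half-life of complex with one exchanged by the forward step with that free ligand at 80 °C: it is 0.758 min, longer than her figure by the factor 4.80. That is no longer short against 1.0 min, so the share should depend on how many clocks a flask has had.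

Red has had 1.32 clocks. For red I commit to one number. If c(complex with one exchanged) is held steady, free ligand stays at 0.833 mM and the way back is set aside, the ratio of complex with two exchanged to complex with one exchanged climbs towards 0.555, the forward constant of the second exchange over that of the third, on a time of 36.4 s. After 1.0 min that gives red a share of 69.1%. In amber the fed complex has stayed 35.0 s on average, which gives 0.770 clocks. At 60 °C the positive 38.0 kJ/mol lowers k4 and the negative −26.0 kJ/mol raises K1, so the clock runs slower there. Green's count therefore stands under amber's, with the same stay on a slower clock, and under blue's, with the same clock and a late charge. For the other flasks my reckoning stops at this order, with green on top.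

The forecast sides with the second speaker and adds figures stepped by hand, and its red figure stands above mine. It names green, with green 82% (77% to 87%), blue 79% (73% to 84%), red 73% (66% to 79%) and amber 76% (70% to 82%). Its ground: “Feeding and the cooler hold both preserve starting complex and limit step 4, so green is highest.”

The simulation gives green: green 85.6%, blue 80.1%, red 70.3%, amber 74.9%, each inside the forecast's range. The first speaker's region comes later. Read at 10.0 min, green stands at 64.7% and red at 65.2%, close together as she said, though not at her 11.5%.

The gap between green and red is 15 percentage points. In the run without the path to dormant form it falls to 3.9 points, and the falling back of complex with one exchanged to starting complex acts with that path. The clock of 0.758 min carries that path in its free ligand. A neighbour of green with 2.4 mM of incoming ligand has a clock of 1.26 min, so green's ratio of complex with two exchanged to complex with one exchanged, 0.169, scales to 0.101, a share of 90.8%, and that neighbour ends at 90.8%.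

(Its constants are made up, and the outcome is calculated.)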